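Numbering follows the depsidone core: ring A = C1–C4 (acyl ring), O5, ring B = C6–C9, O10, C11(=O). Ring C is the seven-membered lactone and ring D the γ-lactone fused at C6–C7.
Enabling feature: the lactone carbonyl carbon (on C7, beside C8–OH) and the lactol carbon (on C6, beside the ether carbon C5a) sit on neighbouring carbons of ring B. Ring D is therefore an ortho-phthalaldehyde whose C7 formyl carbon has been raised to the acid level and whose C6 formyl carbon has taken up an oxygen nucleophile.
Cuts, in order: the two O–acetyl bonds and the ring A acetal (protection); the lactone C(=O)–O bond and the lactol C–OAc bond of ring D together, giving a 6,7-dialdehyde and acetic acid; the ester bond C11–O10 of ring C; the ether bond C4a–O5.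
Forward: rings A and B are bought as benzenes and dressed separately (3 and 5 steps) and joined by SNAr (O5–C4a). Ring C is closed by lactonisation, the 6,7-diol is oxidised to the dialdehyde, and ring D is closed last.
Stereochemistry: the single (S) centre arises in the ring D closure under control of a chiral triazolium-derived carbene, as an acylal that cannot ring-open. It is bared only in the final step, by acyl–oxygen cleavage.

Key step: step 15

Assumption: a 3-hydroxyphthalide-type lactol can racemise through its open formyl acid, so the target lactol is taken to hold its configuration in dry, neutral, aprotic media at or below room temperature; of the two equally accessible mirror images, the catalyst is taken to be the one that delivers the (S) acylal.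

Step 1
Reactants: 1 3-fluoro-5-methylanisole
Product: 2 4-bromo-3-fluoro-5-methylanisole
Conditions: NBS, MeCN, 0 °C to rt
Reagents that add atoms: N-bromosuccinimide, O=C1CCC(=O)N1Br
Why: Electrophilic aromatic bromination with NBS in acetonitrile should go para to the methoxy group, between fluorine and methyl, as it does with 3-fluoroanisole itself.

Step 2
Reactants: 2 4-bromo-3-fluoro-5-methylanisole
Product: 4 3-bromo-2-fluoro-6-methoxy-4-methylbenzaldehyde, via aryllithium 3 (not isolated)
Conditions: LDA, THF, −78 °C; DMF, −78 °C; aq. HCl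
Reagents that add atoms: N,N-dimethylformamide, CN(C)C=O
Why: In this directed ortho-metalation the hydrogen between fluorine and methoxy is by far the most acidic, the amide base leaves the C–Br bond alone, and aryllithium 3 is formylated by DMF below the temperature at which LiF would be lost.

Step 3
Reactants: 4 3-bromo-2-fluoro-6-methoxy-4-methylbenzaldehyde
Product: 5 benzyl 2-fluoro-3-formyl-4-methoxy-6-methylbenzoate
Conditions: Pd(OAc)2 (3 mol%), Xantphos (6 mol%), CO (1 atm), BnOH (1.5 equiv), Et3N, toluene, 90 °C
Reagents that add atoms: carbon monoxide, [C-]#[O+]; benzyl alcohol, OCc1ccccc1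
Why: Palladium-catalysed alkoxycarbonylation of aryl bromides tolerates aldehydes and, with a wide-bite-angle diphosphine, ortho substituents, while the apolar solvent and the weak amine base keep benzyl alcohol from displacing fluoride.

Step 4
Reactants: 6 methyl 3,5-bis(benzyloxy)benzoate
Product: 8 methyl 3,5-bis(benzyloxy)-2-formylbenzoate, via iminium chloride 7 (not isolated)
Conditions: POCl3, DMF, 0 to 80 °C; ice–water
Reagents that add atoms: N,N-dimethylformamide, CN(C)C=O; water, O
Why: Vilsmeier–Haack formylation of 3,5-dialkoxybenzoates attacks the position para to one ether oxygen and ortho to the other (C2, equivalent to C6) and not the site between the two ethers, and benzyl ethers survive the reagent.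

Step 5
Reactants: 8 methyl 3,5-bis(benzyloxy)-2-formylbenzoate
Product: 9 methyl 3,5-bis(benzyloxy)-2-bromo-6-formylbenzoate
Conditions: NBS, MeCN, rt, dark
Reagents that add atoms: N-bromosuccinimide, O=C1CCC(=O)N1Br
Why: Electrophilic aromatic bromination should take the last position that is para to one benzyloxy group and ortho to the other (next to the ester) instead of the site between the two ethers, the same 2,6-pattern that 3,5-dialkoxybenzaldehydes show on double halogenation.

Step 6
Reactants: 9 methyl 3,5-bis(benzyloxy)-2-bromo-6-formylbenzoate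
Product: 10 [4,6-bis(benzyloxy)-3-bromobenzene-1,2-diyl]dimethanol
Conditions: LiAlH4, THF, 0 °C; H2O/aq. NaOH work-up
Reagents that add atoms: none
Why: Hydride reduction with LiAlH4 takes aldehyde and ester to the 1,2-benzenedimethanol while the aryl bromide is inert at 0 °C.

Step 7
Reactants: 10 [4,6-bis(benzyloxy)-3-bromobenzene-1,2-diyl]dimethanol
Product: 11 1,5-bis(benzyloxy)-2-bromo-3,4-bis[(tert-butyldimethylsilyloxy)methyl]benzene
Conditions: TBSCl, imidazole, DMF, rt
Reagents that add atoms: tert-butyldimethylsilyl chloride, CC(C)(C)[Si](C)(C)Cl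
Why: Standard silylation of primary alcohols gives ethers that withstand organolithium, carbonate base, hydrogenolysis and acylation and leave later with fluoride.

Step 8
Reactants: 11 1,5-bis(benzyloxy)-2-bromo-3,4-bis[(tert-butyldimethylsilyloxy)methyl]benzene
Product: 14 2,4-bis(benzyloxy)-5,6-bis[(tert-butyldimethylsilyloxy)methyl]phenol, via aryllithium 12 (not isolated), via lithium triisopropoxyborate 13 (not isolated)
Conditions: B(OiPr)3, then n-BuLi, THF–toluene, −78 °C (in situ quench); 30% H2O2, aq. NaOH, 0 °C
Reagents that add atoms: hydrogen peroxide, OO; triisopropyl borate, CC(C)OB(OC(C)C)OC(C)C (its atoms stay only in 13)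
Why: In this borylation–oxidation the bromine–lithium exchange runs with the borate already present, so aryllithium 12 is trapped before a retro-Brook silyl shift or benzyl ether metalation can set in, and peroxide converts the aryl–boron bond into the phenol.

Step 9
Reactants: 5 benzyl 2-fluoro-3-formyl-4-methoxy-6-methylbenzoate; 14 2,4-bis(benzyloxy)-5,6-bis[(tert-butyldimethylsilyloxy)methyl]phenol
Product: 15 benzyl 2-{2,4-bis(benzyloxy)-5,6-bis[(tert-butyldimethylsilyloxy)methyl]phenoxy}-3-formyl-4-methoxy-6-methylbenzoate
Conditions: K2CO3, DMF, 80 °C, argon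
Reagents that add atoms: none
Why: In this nucleophilic aromatic substitution the fluorine of 5 lies between a formyl and an ester group that both stabilise the Meisenheimer adduct, the only free hydroxyl of 14 is the one at the future C5a, and KF drops out of DMF so that the silyl ethers are spared.

Step 10
Reactants: 15 benzyl 2-{2,4-bis(benzyloxy)-5,6-bis[(tert-butyldimethylsilyloxy)methyl]phenoxy}-3-formyl-4-methoxy-6-methylbenzoate
Product: 16 2-{2,4-dihydroxy-5,6-bis[(tert-butyldimethylsilyloxy)methyl]phenoxy}-3-formyl-4-methoxy-6-methylbenzoic acid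
Conditions: H2 (1 atm), 10% Pd/C, EtOAc, rt, stopped after three equivalents of H2
Reagents that add atoms: none
Why: Catalytic hydrogenolysis cleaves the benzyl ester and both aryl benzyl ethers quickly in ethyl acetate, whereas the doubly ortho-substituted, electron-rich formyl group and the silylated benzylic C–O bonds react far more slowly, a selectivity long used with formyl-bearing depside building blocks.

Step 11
Reactants: 16 2-{2,4-dihydroxy-5,6-bis[(tert-butyldimethylsilyloxy)methyl]phenoxy}-3-formyl-4-methoxy-6-methylbenzoic acid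
Product: 18 4-formyl-3-methoxy-1-methyl-11-oxo-6,7-bis[(tert-butyldimethylsilyloxy)methyl]-11H-dibenzo[b,e][1,4]dioxepin-8-yl acetate, via depsidone phenol 17 (not isolated)
Conditions: DCC, DMAP (cat.), CH2Cl2 (2 mM), rt; then Ac2O, pyridine, 0 °C to rt
Reagents that add atoms: acetic anhydride, CC(=O)OC(C)=O
Why: Carbodiimide (Steglich-type) lactonisation of 2-(2-hydroxyphenoxy)benzoic acids is the classical depsidone closure, only the hydroxyl ortho to the ether oxygen can reach the activated acid (ring C, seven-membered) while the para one cannot, and that remaining phenol is acetylated in the same flask.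

Step 12
Reactants: 18 4-formyl-3-methoxy-1-methyl-11-oxo-6,7-bis[(tert-butyldimethylsilyloxy)methyl]-11H-dibenzo[b,e][1,4]dioxepin-8-yl acetate
Product: 19 4-(dimethoxymethyl)-3-methoxy-1-methyl-11-oxo-6,7-bis[(tert-butyldimethylsilyloxy)methyl]-11H-dibenzo[b,e][1,4]dioxepin-8-yl acetate
Conditions: MeOSiMe3 (3 equiv), Me3SiOTf (5 mol%), CH2Cl2, −78 °C; pyridine quench
Reagents that add atoms: methoxytrimethylsilane, CO[Si](C)(C)C
Why: Noyori acetalisation (alkoxysilane with catalytic silyl triflate) runs under aprotic conditions at low temperature, so the only aldehyde becomes its dimethyl acetal while silyl ethers, aryl acetate and depsidone ester stay, and ring B, now carrying two acyloxy groups, no longer ionises at its benzylic positions.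

Step 13
Reactants: 19 4-(dimethoxymethyl)-3-methoxy-1-methyl-11-oxo-6,7-bis[(tert-butyldimethylsilyloxy)methyl]-11H-dibenzo[b,e][1,4]dioxepin-8-yl acetate
Product: 20 4-(dimethoxymethyl)-6,7-bis(hydroxymethyl)-3-methoxy-1-methyl-11-oxo-11H-dibenzo[b,e][1,4]dioxepin-8-yl acetate
Conditions: HF·pyridine, pyridine, THF, 0 °C; pH 7 buffer; used crude
Reagents that add atoms: none
Why: Fluoride-mediated desilylation in a weakly acidic, water-free medium releases both primary alcohols as neutral hydroxyl groups, so no alkoxide arises that could pull the acetyl group off the neighbouring C8 oxygen, and the acetal has no water to react with.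

Step 14
Reactants: 20 4-(dimethoxymethyl)-6,7-bis(hydroxymethyl)-3-methoxy-1-methyl-11-oxo-11H-dibenzo[b,e][1,4]dioxepin-8-yl acetate
Product: 22 4-(dimethoxymethyl)-6,7-diformyl-3-methoxy-1-methyl-11-oxo-11H-dibenzo[b,e][1,4]dioxepin-8-yl acetate, via bis(alkoxysulfonium) dichloride 21 (not isolated)
Conditions: (COCl)2, DMSO, CH2Cl2, −78 °C; Et3N, −78 to 0 °C; pH 7 buffer
Reagents that add atoms: none
Why: Swern oxidation activates both hydroxyl groups as 21 before base is added, so no hydroxy aldehyde is left to close to a lactol and over-oxidise, which makes it the standard way from 1,2-benzenedimethanols to ortho-phthalaldehydes.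

Step 15
Reactants: 22 4-(dimethoxymethyl)-6,7-diformyl-3-methoxy-1-methyl-11-oxo-11H-dibenzo[b,e][1,4]dioxepin-8-yl acetate; 23 acetic acid
Product: 26 (1S)-11-(dimethoxymethyl)-10-methoxy-8-methyl-3,7-dioxo-1,3-dihydro-7H-isobenzofuro[4,5-b][1,4]benzodioxepine-1,4-diyl diacetate, via acyl azolium acetate 24 (not isolated), via hemiacylal alkoxide 25 (not isolated)
Conditions: cis-2-mesityl-5a,10b-dihydro-4H,6H-indeno[2,1-b][1,2,4]triazolo[4,3-d][1,4]oxazin-2-ium tetrafluoroborate (20 mol%, whichever enantiomer leads to the 1S acylal), 3,3',5,5'-tetra-tert-butyldiphenoquinone (1.2 equiv), AcOH (1.5 equiv), i-Pr2NEt (1.5 equiv), 4 Å MS, CH2Cl2, −20 °C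
Reagents that add atoms: acetic acid 23, CC(=O)O
Why: The carbene adds to the C7 formyl group, the Breslow intermediate is oxidised by the diphenoquinone to acyl azolium 24, acetate adds reversibly to the neighbouring C6 formyl group to give hemiacylal alkoxide 25, and its oxygen attacks the acyl azolium carbonyl, which forms the lactone C–O bond and frees the carbene. The closest known reaction type is the carbene-catalysed oxidative, enantioselective acetalisation of carboxylic acids with ortho-phthalaldehydes to phthalidyl esters. Ring D closes in the 5-exo-trig mode at the acyl azolium carbonyl. The two hemiacylal enantiomers interconvert by loss and re-addition of acetate and the chiral azolium next door acylates one of them faster, so the (S) centre is set by the catalyst in a dynamic kinetic resolution and is locked at once as an acylal. The step needs the bulky carbene to choose C7 over C6: the C6 formyl group is walled in by O5 and by the dimethoxymethyl group of ring A across the folded ring C and admits only the small acetate, whereas the C7 formyl group has a flat, weakly donating acetoxy neighbour. The ring A aldehyde is masked, the C11 ester is shielded by two ortho substituents, and because the phenol ester and the nucleophile carry the same acyl group any acetyl exchange is degenerate.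

Step 16
Reactants: 26 (1S)-11-(dimethoxymethyl)-10-methoxy-8-methyl-3,7-dioxo-1,3-dihydro-7H-isobenzofuro[4,5-b][1,4]benzodioxepine-1,4-diyl diacetate
Product: 27 (1S)-11-formyl-10-methoxy-8-methyl-3,7-dioxo-1,3-dihydro-7H-isobenzofuro[4,5-b][1,4]benzodioxepine-1,4-diyl diacetate
Conditions: silica gel loaded with 10% aq. oxalic acid, CH2Cl2, rt
Reagents that add atoms: water, O
Why: Acid-catalysed acetal hydrolysis on wet silica is selective because the acetal carbon on electron-rich ring A ionises easily whereas the acylal carbon, held between a lactone oxygen and an electron-poor ring, does not, so the stereocentre is not touched.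

Step 17
Reactants: 27 (1S)-11-formyl-10-methoxy-8-methyl-3,7-dioxo-1,3-dihydro-7H-isobenzofuro[4,5-b][1,4]benzodioxepine-1,4-diyl diacetate
Product: 28 (1S)-1,4-dihydroxy-10-methoxy-8-methyl-3,7-dioxo-1,3-dihydro-7H-isobenzofuro[4,5-b][1,4]benzodioxepine-11-carbaldehyde
Conditions: immobilised Burkholderia cepacia lipase, n-BuOH (10 equiv), dry t-BuOMe, 25 °C; filtration, evaporation below rt
Reagents that add atoms: none
Why: Lipase-catalysed alcoholysis passes both acetyl groups to butanol through an acyl-enzyme and breaks only acyl–oxygen bonds, a mode known for aryl acetates and for γ-acyloxy lactones, so the C–O bond at the stereocentre stays and the lactol is released as a neutral hydroxyl group in a base-free aprotic medium.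

Compound list
1 | 3-fluoro-5-methylanisole | COc1cc(C)cc(F)c1 | starting material
2 | 4-bromo-3-fluoro-5-methylanisole | COc1cc(C)c(Br)c(F)c1 | intermediate
3 | 4-bromo-3-fluoro-2-lithio-5-methylanisole | COc1cc(C)c(Br)c(F)c1[Li] | intermediate
4 | 3-bromo-2-fluoro-6-methoxy-4-methylbenzaldehyde | COc1cc(C)c(Br)c(F)c1C=O | intermediate
5 | benzyl 2-fluoro-3-formyl-4-methoxy-6-methylbenzoate | COc1cc(C)c(C(=O)OCc2ccccc2)c(F)c1C=O | intermediate
6 | methyl 3,5-bis(benzyloxy)benzoate | COC(=O)c1cc(OCc2ccccc2)cc(OCc2ccccc2)c1 | starting material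
7 | [2,4-bis(benzyloxy)-6-(methoxycarbonyl)benzylidene]dimethylammonium chloride | COC(=O)c1cc(OCc2ccccc2)cc(OCc2ccccc2)c1C=[N+](C)C.[Cl-] | intermediate
8 | methyl 3,5-bis(benzyloxy)-2-formylbenzoate | COC(=O)c1cc(OCc2ccccc2)cc(OCc2ccccc2)c1C=O | intermediate
9 | methyl 3,5-bis(benzyloxy)-2-bromo-6-formylbenzoate | COC(=O)c1c(Br)c(OCc2ccccc2)cc(OCc2ccccc2)c1C=O | intermediate
10 | [4,6-bis(benzyloxy)-3-bromobenzene-1,2-diyl]dimethanol | Brc1c(OCc2ccccc2)cc(OCc2ccccc2)c(CO)c1CO | intermediate
11 | 1,5-bis(benzyloxy)-2-bromo-3,4-bis[(tert-butyldimethylsilyloxy)methyl]benzene | Brc1c(OCc2ccccc2)cc(OCc2ccccc2)c(CO[Si](C)(C)C(C)(C)C)c1CO[Si](C)(C)C(C)(C)C | intermediate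
12 | aryllithium from 11 (Li in place of Br) | [Li]c1c(OCc2ccccc2)cc(OCc2ccccc2)c(CO[Si](C)(C)C(C)(C)C)c1CO[Si](C)(C)C(C)(C)C | intermediate
13 | lithium aryl(triisopropoxy)borate from 12 | [Li+].CC(C)O[B-](OC(C)C)(OC(C)C)c1c(OCc2ccccc2)cc(OCc2ccccc2)c(CO[Si](C)(C)C(C)(C)C)c1CO[Si](C)(C)C(C)(C)C | intermediate
14 | 2,4-bis(benzyloxy)-5,6-bis[(tert-butyldimethylsilyloxy)methyl]phenol | Oc1c(OCc2ccccc2)cc(OCc2ccccc2)c(CO[Si](C)(C)C(C)(C)C)c1CO[Si](C)(C)C(C)(C)C | intermediate
15 | benzyl 2-{2,4-bis(benzyloxy)-5,6-bis[(tert-butyldimethylsilyloxy)methyl]phenoxy}-3-formyl-4-methoxy-6-methylbenzoate | COc1cc(C)c(C(=O)OCc2ccccc2)c(Oc2c(OCc3ccccc3)cc(OCc3ccccc3)c(CO[Si](C)(C)C(C)(C)C)c2CO[Si](C)(C)C(C)(C)C)c1C=O | intermediate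
16 | 2-{2,4-dihydroxy-5,6-bis[(tert-butyldimethylsilyloxy)methyl]phenoxy}-3-formyl-4-methoxy-6-methylbenzoic acid | COc1cc(C)c(C(=O)O)c(Oc2c(O)cc(O)c(CO[Si](C)(C)C(C)(C)C)c2CO[Si](C)(C)C(C)(C)C)c1C=O | intermediate
17 | 8-hydroxy-3-methoxy-1-methyl-11-oxo-6,7-bis[(tert-butyldimethylsilyloxy)methyl]-11H-dibenzo[b,e][1,4]dioxepine-4-carbaldehyde | COc1cc(C)c2c(c1C=O)Oc1c(cc(O)c(CO[Si](C)(C)C(C)(C)C)c1CO[Si](C)(C)C(C)(C)C)OC2=O | intermediate
18 | 4-formyl-3-methoxy-1-methyl-11-oxo-6,7-bis[(tert-butyldimethylsilyloxy)methyl]-11H-dibenzo[b,e][1,4]dioxepin-8-yl acetate | COc1cc(C)c2c(c1C=O)Oc1c(cc(OC(C)=O)c(CO[Si](C)(C)C(C)(C)C)c1CO[Si](C)(C)C(C)(C)C)OC2=O | intermediate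
19 | 4-(dimethoxymethyl)-3-methoxy-1-methyl-11-oxo-6,7-bis[(tert-butyldimethylsilyloxy)methyl]-11H-dibenzo[b,e][1,4]dioxepin-8-yl acetate | COc1cc(C)c2c(c1C(OC)OC)Oc1c(cc(OC(C)=O)c(CO[Si](C)(C)C(C)(C)C)c1CO[Si](C)(C)C(C)(C)C)OC2=O | intermediate
20 | 4-(dimethoxymethyl)-6,7-bis(hydroxymethyl)-3-methoxy-1-methyl-11-oxo-11H-dibenzo[b,e][1,4]dioxepin-8-yl acetate | COc1cc(C)c2c(c1C(OC)OC)Oc1c(cc(OC(C)=O)c(CO)c1CO)OC2=O | intermediate
21 | bis(alkoxysulfonium) dichloride of 20 (both CH2OH as CH2O–S(+)Me2) | COc1cc(C)c2c(c1C(OC)OC)Oc1c(cc(OC(C)=O)c(CO[S+](C)C)c1CO[S+](C)C)OC2=O.[Cl-].[Cl-] | intermediate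
22 | 4-(dimethoxymethyl)-6,7-diformyl-3-methoxy-1-methyl-11-oxo-11H-dibenzo[b,e][1,4]dioxepin-8-yl acetate | COc1cc(C)c2c(c1C(OC)OC)Oc1c(cc(OC(C)=O)c(C=O)c1C=O)OC2=O | intermediate
23 | acetic acid | CC(=O)O | starting material
24 | acyl azolium acetate: C7 carbonyl carbon of 22 bonded to the carbene carbon of the cis-fused N-mesityl triazolium, C6 formyl intact (catalyst configuration not encoded in the SMILES of 24 and 25) | COc1cc(C)c2c(c1C(OC)OC)Oc1c(cc(OC(C)=O)c(C(=O)c3n4C5C(Cc6ccccc56)OCc4n[n+]3-c7c(C)cc(C)cc7C)c1C=O)OC2=O.CC(=O)[O-] | intermediate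
25 | (R)-hemiacylal alkoxide: acetate added to the C6 formyl group of 24 (zwitterion) | COc1cc(C)c2c(c1C(OC)OC)Oc1c(cc(OC(C)=O)c(C(=O)c3n4C5C(Cc6ccccc56)OCc4n[n+]3-c7c(C)cc(C)cc7C)c1[C@@H](OC(C)=O)[O-])OC2=O | intermediate
26 | (1S)-11-(dimethoxymethyl)-10-methoxy-8-methyl-3,7-dioxo-1,3-dihydro-7H-isobenzofuro[4,5-b][1,4]benzodioxepine-1,4-diyl diacetate | COc1cc(C)c2c(c1C(OC)OC)Oc1c(cc(OC(C)=O)c3c1[C@@H](OC(C)=O)OC3=O)OC2=O | intermediate
27 | (1S)-11-formyl-10-methoxy-8-methyl-3,7-dioxo-1,3-dihydro-7H-isobenzofuro[4,5-b][1,4]benzodioxepine-1,4-diyl diacetate | COc1cc(C)c2c(c1C=O)Oc1c(cc(OC(C)=O)c3c1[C@@H](OC(C)=O)OC3=O)OC2=O | intermediate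
28 | (1S)-1,4-dihydroxy-10-methoxy-8-methyl-3,7-dioxo-1,3-dihydro-7H-isobenzofuro[4,5-b][1,4]benzodioxepine-11-carbaldehyde | COc1cc(C)c2c(c1C=O)Oc1c(cc(O)c3c1[C@@H](O)OC3=O)OC2=O | target

Total step count: 17. Longest linear sequence: 14 (steps 4–17, from 6). Ring A takes steps 1–3 and enters at step 9.

Steps most likely to fail

Step 15. The carbene may also engage the C6 formyl group (regiochemical leakage). It may tell the two hemiacylal enantiomers apart too poorly, or it may strip the activated aryl acetate. Fallback: regiocontrol and enantiocontrol are handed to two different catalysts.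
- Setting out from 22, an achiral triazolium salt chosen only for its bulk is used: 2-(2,6-diisopropylphenyl)-6,7-dihydro-5H-pyrrolo[2,1-c][1,2,4]triazol-2-ium tetrafluoroborate. With the same diphenoquinone and water in THF it should oxidise the exposed C7 formyl group to the acid, which closes onto the C6 formyl group to give racemic lactol F1.
- F1 is then acetylated with Ac2O and i-Pr2NEt under a chiral isothiourea catalyst (HyperBTM) in an acylative dynamic kinetic resolution. This is a known entry to enantioenriched phthalidyl esters: the lactol racemises through its open formyl acid while one enantiomer is acylated faster.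
- Any phenol bared in the first operation is re-acetylated, and the route is rejoined at 26.

Step 17. The lipase may not accept the crowded acylal, whose (S) arrangement need not match the usual preference of lipases for secondary alcohols. A slow reaction would give the liberated lactol time to lose its configuration by ring opening. Fallback: recognition is moved from the alcohol part to the acyl part by changing the acid built in at the ring D closure.
- From 22, the conditions of step 15 with butanoic acid in place of 23 should give (S)-lactol butanoate F2.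
- The conditions of step 16 then give formyl butanoate F3.
- Candida rugosa lipase prefers medium-chain acyl groups and has a wide alcohol pocket. With butan-1-ol in dry t-BuOMe it should remove the butanoyl and acetyl groups and arrive at 28.

Step 9. Attack of the doubly ortho-substituted phenoxide on a carbon flanked by a formyl group and a twisted benzyl ester may be too slow. Desilylation by the liberated fluoride or oxidation of the electron-rich phenoxide could then take over. Fallback: ether formation and carbonylation change places.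
- In bromide 4 the C–F carbon has a single bromine atom beside it instead of the out-of-plane ester and is still activated by the ortho formyl group. It is coupled with 14 (K2CO3, DMF, 100 °C) to give bromo diaryl ether F4.
- Alkoxycarbonylation of F4 with Pd(OAc)2, di(1-adamantyl)-n-butylphosphine, CO, BnOH and Et3N leads to 15.

Further compounds
F1 | step 15 | racemic 11-(dimethoxymethyl)-1-hydroxy-10-methoxy-8-methyl-3,7-dioxo-1,3-dihydro-7H-isobenzofuro[4,5-b][1,4]benzodioxepin-4-yl acetate | COc1cc(C)c2c(c1C(OC)OC)Oc1c(cc(OC(C)=O)c3c1C(O)OC3=O)OC2=O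
F2 | step 17 | (1S)-4-acetoxy-11-(dimethoxymethyl)-10-methoxy-8-methyl-3,7-dioxo-1,3-dihydro-7H-isobenzofuro[4,5-b][1,4]benzodioxepin-1-yl butanoate | COc1cc(C)c2c(c1C(OC)OC)Oc1c(cc(OC(C)=O)c3c1[C@@H](OC(=O)CCC)OC3=O)OC2=O
F3 | step 17 | (1S)-4-acetoxy-11-formyl-10-methoxy-8-methyl-3,7-dioxo-1,3-dihydro-7H-isobenzofuro[4,5-b][1,4]benzodioxepin-1-yl butanoate | COc1cc(C)c2c(c1C=O)Oc1c(cc(OC(C)=O)c3c1[C@@H](OC(=O)CCC)OC3=O)OC2=O
F4 | step 9 | 2-{2,4-bis(benzyloxy)-5,6-bis[(tert-butyldimethylsilyloxy)methyl]phenoxy}-3-bromo-6-methoxy-4-methylbenzaldehyde | COc1cc(C)c(Br)c(Oc2c(OCc3ccccc3)cc(OCc3ccccc3)c(CO[Si](C)(C)C(C)(C)C)c2CO[Si](C)(C)C(C)(C)C)c1C=O
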